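## The problem

The target (17) is a 2,3-dihydrobenzofuran. Ring A (5-allyl, 7-methoxy) is fused to the dihydrofuran, C2 carries the 4-hydroxy-3-methoxyphenyl ring B, and C3 carries a methylene (C9) that is ether-linked to a second eugenol unit, ring C. There are only two stereocentres, C2 (S) and C3 (R); they are adjacent and trans. C3 can steer C2, because the benzylic C2–O bond next to a para-oxygenated aryl group can open and reclose, and trans is the thermodynamic isomer. The reverse does not hold, and nothing in the molecule fixes the absolute configuration, so it must come from outside. The two allyl groups rule out hydrogenation, electrophilic halogen, strong oxidants and prolonged strong base or metal hydride, which isomerise allyl to propenyl. The free phenol and the acid-sensitive benzylic C2–O bond limit the end game to mild conditions. The enabling feature is that the C2–C3 bond is the former C2=C3 bond of a benzofuran. C3 is the nucleophilic β-carbon of an enol ether and C2 is stabilised as a cation by O1. If C2 carries a tetracoordinate boron, that charge is quenched by a 1,2-shift of a boron ligand. The trans relation is then an anti addition across C2=C3, and the C2–H bond derives from a C–B bond.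

## Retrosynthesis

**17 from 16.** Only the O–CH2OCH3 bond of a methoxymethyl ether on the ring B phenol is cut. The group is chosen because it survives aryllithium formation, borate chemistry and fluoride. A silyl ether would fall in the fluoride step while boron still sits at C2, and a benzyl ether would need hydrogenolysis, which the allyl groups forbid. The forward step needs only mild acid.

**16 from 15.** The C2–H bond is traced back to a C2–B bond. Boron is what makes C2 an acceptor for an aryl group, so it is kept as a placeholder for hydrogen. Oxidation of the C–B bond would give the wrong oxidation level (a lactol). The forward step must replace boron by hydrogen with retention.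

**15 from 4, 12 and 7 (through 13 and 14).** The bonds C3–C9 and C2–C1' are cut together. Neighbouring cuts are weaker:
- Cutting C9–O (late etherification of a C9 alcohol) costs a step and a protecting group.
- Cutting C2–O1 (phenol closure onto a benzylic cation) needs an acyclic precursor with C3 already set.
- Cutting C3–C3a calls for radical chemistry with only kinetic control of C3.

The chosen cut removes both stereocentres at once and leaves three achiral aromatic pieces: the 2-lithiobenzofuran 13 (made in the flask from bromide 4), the guaiacyl boronate 12 and the chloromethyl ether 7. The forward reaction must attack C3 of borate 14, shift the aryl group anti, and distinguish the two faces through the diol on boron.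

**4 from 1 via 2 and 3.** Lithium is placed at C2 by bromine–lithium exchange on 4, not by deprotonation of the parent benzofuran. This avoids competing metalation of the doubly activated allylic–benzylic CH2. Bromide 4 comes from dibromoalkene 3 by intramolecular C–O coupling (O1–C2 cut), 3 from salicylaldehyde 2 by dibromo-olefination, and 2 from eugenol (1) by ortho-formylation.

**7 from 1 and 5 via 6.** The C9–Cl bond is traced to a C9–S bond and the O–C9 bond to alkylation of eugenol (1) with chloromethyl methyl sulfide (5). The CH2 of 5 becomes C9 of the target.

**12 from 8 and 10 via 9 and 11.** The C–B bond comes from bromine–lithium exchange and borylation of the protected bromophenol 9 (from 8). The B–O bonds come from condensation of boronic acid 11 with the C2-symmetric diol 10, which is recovered after step 9.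

## Roads not taken

**Alternative 1:** The cut is C3–C9, made by cyclopropanation of a benzofuran double bond, with the C2–C9 bond formed temporarily and broken later. In the forward key step the carbene from ethyl diazoacetate, on CuOTf with a tert-butyl bis(oxazoline) ligand, adds to the furan double bond of a brominated benzofuran to give the exo cyclopropane A1.
- Merit: the absolute configuration of C3 comes from a catalytic asymmetric reaction with a track record on furans and benzofurans. In this respect it is better founded than induction by a diol on boron.
- Weak points: A1 contains neither ring B nor ring C nor the allyl group (bromine is a placeholder). C9 arrives carrying an ester carbon the target lacks, so a degradative C–C to C–O exchange is needed. After opening, ring B must be added to a C2 oxocarbenium ion in a separate arylation, followed by etherification and cross-coupling.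
- Comparison: the chosen plan joins all three arenes and both stereocentres in one operation, with no degradation and roughly half the linear length. Against the better enantiocontrol of A1 it sets separable diastereomers, since the diol stays in 15.

**Alternative 2:** The cuts are C3–C3a (aryl radical 5-exo closure) and C9–O (dioxygen capture). Bu3SnH under air converts an ortho-iodoaryl 1-arylallyl ether into the C3a radical, which adds to the internal alkene carbon. The C9 radical takes up dioxygen, and PPh3 reduces the hydroperoxide to the alcohol A2.
- Merit: C2 can be installed beforehand by established asymmetric allylic etherification, so the absolute configuration rests on firmer ground than in the chosen plan. The closure is reliable and oxygenates C9 directly.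
- Weak points: C3 is set relative to C2 under kinetic radical control, where trans is preferred but not enforced and cannot be corrected afterwards. Peroxyl and stannyl radicals threaten the allylic–benzylic C–H bonds, and reduction to the 3-methyl compound competes with oxygen capture. A2 still lacks ring C, so etherification and desilylation follow.
- Comparison: the chosen plan sets against this a trans relation fixed by mechanism (anti shift), the inclusion of ring C in the key step, and no tin.

**Alternative 3:** The cuts are C3a–C7a, C6–C7 and C7–O, so ring A is built from a furan while the dihydrofuran closes. AuCl3 or Ph3PAuNTf2 activates an alkynyl ether, the tethered furan attacks it and the furan oxygen is relocated as the C7 phenol, giving A3.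
- Merit: a catalytic, atom-economical step that closes two rings with the oxygen pattern of ring A fixed by mechanism. In catalytic economy it is better than the chosen plan, which uses stoichiometric organolithium and a stoichiometric chiral diol.
- Weak points: both stereocentres must already be present in an acyclic, labile ynol ether, so the stereochemical problem is moved to an anti-selective acyclic construction and not solved. A3 still needs selective O-methylation at C7 and deprotection.
- Comparison: the chosen plan sets against this intact aromatic rings from eugenol (1), both stereocentres made in the key step, and a much shorter sequence.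

Key step: step 8

Assumption: the (R,R)-diol 10 is taken to favour the (2S,3R) adduct 15. The sense of induction cannot be predicted with confidence, and if it proves opposite the (S,S)-diol is used with no other change.

## Route

Step 1
Reactants: 1 eugenol (4-allyl-2-methoxyphenol)
Product: 2 5-allyl-2-hydroxy-3-methoxybenzaldehyde
Conditions: MgCl2, Et3N, (CH2O)n, MeCN, reflux; aq. HCl work-up
Reagents that add atoms: paraformaldehyde (formaldehyde), C=O
Why: Magnesium phenoxide-directed ortho-formylation (Casnati–Skattebøl) should attack the only free ortho position of 1, and the near-neutral conditions leave the allyl group untouched.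

Step 2
Reactants: 2 5-allyl-2-hydroxy-3-methoxybenzaldehyde
Product: 3 4-allyl-2-(2,2-dibromovinyl)-6-methoxyphenol
Conditions: CBr4, PPh3, CH2Cl2, 0 °C
Reagents that add atoms: carbon tetrabromide, BrC(Br)(Br)Br
Why: Ramirez dibromo-olefination (first half of the Corey–Fuchs sequence) with Ph3P=CBr2 is established on free salicylaldehydes, and the ylide ignores the isolated alkene.

Step 3
Reactants: 3 4-allyl-2-(2,2-dibromovinyl)-6-methoxyphenol
Product: 4 5-allyl-2-bromo-7-methoxybenzofuran
Conditions: CuI (5 mol %), K3PO4, THF, 80 °C
Reagents that add atoms: none
Why: Copper-catalysed intramolecular Ullmann-type C–O coupling of the phenoxide with the bromide cis to the ring should close the furan and leave the second bromide as the C2 handle, a known route from gem-dibromovinyl phenols to 2-bromobenzofurans.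

Step 4
Reactants: 1 eugenol, 5 chloromethyl methyl sulfide
Product: 6 4-allyl-2-methoxy-1-[(methylsulfanyl)methoxy]benzene (eugenyl methylthiomethyl ether)
Conditions: NaH, DMF, 0 °C; then 5, NaI (cat.), rt
Reagents that add atoms: none
Why: Williamson O-alkylation of sodium eugenolate with the α-chloro sulfide under iodide catalysis is the standard preparation of aryl methylthiomethyl ethers.

Step 5
Reactants: 6 eugenyl methylthiomethyl ether
Product: 7 4-allyl-1-(chloromethoxy)-2-methoxybenzene (eugenyl chloromethyl ether)
Conditions: SO2Cl2 (1.0 equiv), cyclohexene (10 equiv), CH2Cl2, −78 → 0 °C; volatiles off, short-path distillation, used at once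
Reagents that add atoms: sulfuryl chloride, O=S(=O)(Cl)Cl
Why: S-Chlorination of the O,S-acetal and fragmentation to the aryloxymethyl oxocarbenium ion, which collapses with chloride, is the known conversion of methylthiomethyl ethers into chloromethyl ethers; excess cyclohexene scavenges the methanesulfenyl chloride before it can add to the allyl group.

Step 6
Reactants: 8 4-bromo-2-methoxyphenol
Product: 9 4-bromo-2-methoxy-1-(methoxymethoxy)benzene
Conditions: MOMCl, i-Pr2NEt, CH2Cl2, 0 °C → rt
Reagents that add atoms: chloromethyl methyl ether, COCCl
Why: Standard phenol protection as the methoxymethyl ether, which withstands organolithiums and fluoride and leaves with mild acid.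

Step 7
Reactants: 9 4-bromo-2-methoxy-1-(methoxymethoxy)benzene, 10 (1R,2R)-1,2-dicyclohexylethane-1,2-diol
Product: 12 (4R,5R)-4,5-dicyclohexyl-2-[3-methoxy-4-(methoxymethoxy)phenyl]-1,3,2-dioxaborolane, via the free arylboronic acid 11 (not isolated)
Conditions: n-BuLi, THF, −78 °C; B(Oi-Pr)3, −78 °C → rt; aq. NH4Cl; then 10, 4 Å MS, toluene, rt
Reagents that add atoms: triisopropyl borate, CC(C)OB(OC(C)C)OC(C)C
Why: Bromine–lithium exchange outruns ortho-lithiation at −78 °C, borate quench and mild hydrolysis give 11, and condensation with the diol is driven by removal of water; the diol stereocentres are not touched.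

Step 8
Reactants: 4 5-allyl-2-bromo-7-methoxybenzofuran, 12 (4R,5R)-4,5-dicyclohexyl-2-[3-methoxy-4-(methoxymethoxy)phenyl]-1,3,2-dioxaborolane, 7 eugenyl chloromethyl ether
Product: 15 (4R,5R)-2-{(2S,3R)-5-allyl-3-[(4-allyl-2-methoxyphenoxy)methyl]-7-methoxy-2-[3-methoxy-4-(methoxymethoxy)phenyl]-2,3-dihydrobenzofuran-2-yl}-4,5-dicyclohexyl-1,3,2-dioxaborolane, via 5-allyl-2-lithio-7-methoxybenzofuran 13 (not isolated), via lithium benzofuranyl(aryl)borate complex 14 (not isolated)
Conditions: 4, t-BuLi (2.0 equiv), THF, −78 °C; 12, −78 → 0 °C; 7, −78 °C → rt; separation of diastereomers on SiO2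
Reagents that add atoms: none
Why: Proposed new method: Bromine–lithium exchange on 4 gives 13 faster than allylic deprotonation, and 13 adds to the boron of 12 to give the tetracoordinate borate 14. In 14 the benzofuran C3 is the β-carbon of an enol ether pushed by anionic boron, so it attacks the oxocarbenium-like carbon of 7 as chloride leaves (C3–C9), and the charge arising at C2 is quenched by 1,2-migration of the guaiacyl group from boron (C2–C1'); no ring is closed. The closest known reaction type is the electrophile-induced dearomative 1,2-metallate rearrangement of indol-2-yl, furan-2-yl and benzofuran-2-yl boronate complexes with alkyl halides and other carbon electrophiles; the α-chloro ether partner and facial control by a diol on boron are the untested parts. The aryl group enters C2 antiperiplanar to the incoming electrophile, so C1' and C9 end up trans and boron takes the place of the later C2–H; this relative configuration is inherent in the mechanism. The absolute configuration of C3, and with it C2, depends on which face of the benzofuran is attacked, and the only chiral element is the (R,R)-diol on boron, whose cyclohexyl groups differentiate the two rotamers about the C2–B bond. Because the diol stays in the product, the two anti adducts are diastereomers, and 15 should be obtained pure by chromatography or crystallisation, so enantiopurity does not rest on the level of induction alone. Site selectivity for C3 over the guaiacyl ring follows from the lower aromatic stabilisation of the furan ring, and no free organolithium remains to consume 7.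

Step 9
Reactants: 15 the 2-boryl dihydrobenzofuran
Product: 16 (2S,3R)-5-allyl-3-[(4-allyl-2-methoxyphenoxy)methyl]-7-methoxy-2-[3-methoxy-4-(methoxymethoxy)phenyl]-2,3-dihydrobenzofuran
Conditions: TBAF·3H2O, toluene, 50 °C
Reagents that add atoms: none
Why: Fluoride-promoted protodeboronation of tertiary benzylic boronic esters proceeds with retention through a hydrated fluoroborate, so hydrogen should take the position of boron cis to C9 and leave the aryl group trans; C3 is not involved, and the methoxymethyl ether, aryl ethers and allyl groups are inert to fluoride.

Step 10
Reactants: 16 the methoxymethyl-protected target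
Product: 17 4-{(2S,3R)-5-allyl-3-[(4-allyl-2-methoxyphenoxy)methyl]-7-methoxy-2,3-dihydrobenzofuran-2-yl}-2-methoxyphenol (target)
Conditions: HCl (2 M aq.), MeOH–THF, 45 °C
Reagents that add atoms: none
Why: Acid-catalysed acetal exchange removes the aryl methoxymethyl ether under conditions too mild to isomerise the allyl groups; should the benzylic C2–O bond open reversibly, reclosure favours the trans isomer already present.

## Compound list

1 | eugenol (4-allyl-2-methoxyphenol) | C=CCc1ccc(O)c(OC)c1 | starting material
2 | 5-allyl-2-hydroxy-3-methoxybenzaldehyde | O=Cc1cc(CC=C)cc(OC)c1O | intermediate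
3 | 4-allyl-2-(2,2-dibromovinyl)-6-methoxyphenol | BrC(Br)=Cc1cc(CC=C)cc(OC)c1O | intermediate
4 | 5-allyl-2-bromo-7-methoxybenzofuran | Brc1cc2cc(CC=C)cc(OC)c2o1 | intermediate
5 | chloromethyl methyl sulfide | CSCCl | starting material
6 | 4-allyl-2-methoxy-1-[(methylsulfanyl)methoxy]benzene | C=CCc1ccc(OCSC)c(OC)c1 | intermediate
7 | 4-allyl-1-(chloromethoxy)-2-methoxybenzene | C=CCc1ccc(OCCl)c(OC)c1 | intermediate
8 | 4-bromo-2-methoxyphenol | COc1cc(Br)ccc1O | starting material
9 | 4-bromo-2-methoxy-1-(methoxymethoxy)benzene | COCOc1ccc(Br)cc1OC | intermediate
10 | (1R,2R)-1,2-dicyclohexylethane-1,2-diol | O[C@H](C1CCCCC1)[C@H](O)C1CCCCC1 | starting material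
11 | [3-methoxy-4-(methoxymethoxy)phenyl]boronic acid | COCOc1ccc(B(O)O)cc1OC | intermediate
12 | (4R,5R)-4,5-dicyclohexyl-2-[3-methoxy-4-(methoxymethoxy)phenyl]-1,3,2-dioxaborolane | COCOc1ccc(B2O[C@H](C3CCCCC3)[C@@H](C3CCCCC3)O2)cc1OC | intermediate
13 | 5-allyl-2-lithio-7-methoxybenzofuran | [Li]c1cc2cc(CC=C)cc(OC)c2o1 | intermediate
14 | lithium (4R,5R)-2-(5-allyl-7-methoxybenzofuran-2-yl)-4,5-dicyclohexyl-2-[3-methoxy-4-(methoxymethoxy)phenyl]-1,3,2-dioxaborolan-2-uide | [Li+].C=CCc1cc(OC)c2oc(cc2c1)[B-]1(c2ccc(OCOC)c(OC)c2)O[C@H](C2CCCCC2)[C@@H](C2CCCCC2)O1 | intermediate
15 | (4R,5R)-2-{(2S,3R)-5-allyl-3-[(4-allyl-2-methoxyphenoxy)methyl]-7-methoxy-2-[3-methoxy-4-(methoxymethoxy)phenyl]-2,3-dihydrobenzofuran-2-yl}-4,5-dicyclohexyl-1,3,2-dioxaborolane | C=CCc1ccc(OC[C@H]2c3cc(CC=C)cc(OC)c3O[C@]2(B2O[C@H](C3CCCCC3)[C@@H](C3CCCCC3)O2)c2ccc(OCOC)c(OC)c2)c(OC)c1 | intermediate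
16 | (2S,3R)-5-allyl-3-[(4-allyl-2-methoxyphenoxy)methyl]-7-methoxy-2-[3-methoxy-4-(methoxymethoxy)phenyl]-2,3-dihydrobenzofuran | C=CCc1ccc(OC[C@H]2c3cc(CC=C)cc(OC)c3O[C@@H]2c2ccc(OCOC)c(OC)c2)c(OC)c1 | intermediate
17 | 4-{(2S,3R)-5-allyl-3-[(4-allyl-2-methoxyphenoxy)methyl]-7-methoxy-2,3-dihydrobenzofuran-2-yl}-2-methoxyphenol | C=CCc1ccc(OC[C@H]2c3cc(CC=C)cc(OC)c3O[C@@H]2c2ccc(O)c(OC)c2)c(OC)c1 | target

## Step count and risk

Total: 10 steps. Longest linear sequence: 6 steps (1, 2, 3, 8, 9, 10, from eugenol).

**Step 8 (key step).** Three things are most likely to go wrong:
- Weak or reversed facial discrimination by the diol, which halves the throughput of 15.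
- Slow ionisation of the aryloxymethyl chloride, so that the borate decomposes or is protonated before C3 attack.
- Allylic metalation during the exchange.

The first is met inside the plan by diastereomer separation and by the antipodal diol. If the rearrangement itself fails, a fallback built only from known reactions sets out from 4 and 12 and rejoins the route at 16.
- Suzuki–Miyaura coupling of 4 with 12 (Pd(PPh3)4, aq. K2CO3, dioxane) would give 5-allyl-7-methoxy-2-[3-methoxy-4-(methoxymethoxy)phenyl]benzofuran F1.
- Bromination at C3 with N-bromosuccinimide would give the 3-bromo compound F2.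
- Bromine–lithium exchange (n-BuLi, −78 °C) and quenching with methyl chloroformate would give methyl 5-allyl-7-methoxy-2-[3-methoxy-4-(methoxymethoxy)phenyl]benzofuran-3-carboxylate F3.
- Dissolving-metal conjugate reduction with Mg in MeOH would give the racemic trans methyl 2,3-dihydrobenzofuran-3-carboxylate F4, trans by equilibration of the ester-bearing C3.
- LiAlH4 reduction and resolution on a chiral stationary phase would give [(2S,3R)-5-allyl-7-methoxy-2-[3-methoxy-4-(methoxymethoxy)phenyl]-2,3-dihydrobenzofuran-3-yl]methanol F5.
- Mitsunobu etherification of F5 with eugenol (1) (PPh3, diisopropyl azodicarboxylate) would give 16.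

This route is longer and relies on resolution, but every step is of a known type.

**Step 9.** Retention may be eroded if a free C2 carbanion escapes and is protonated from either face, and fluoride may attack the hindered α-oxy boronate only slowly. The fallback hands control of C2 to thermodynamics.
- From 15, radical protodeboronation (PhLi, then Mn(OAc)3·2H2O and 4-tert-butylcatechol) would give 16 together with its (2R,3R) cis epimer F7.
- Treating the mixture with CF3CO2H in CH2Cl2 should remove the methoxymethyl group and equilibrate C2 through reversible opening of the benzylic C2–O bond.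
- C3 is unaffected, so both epimers converge on the trans target 17.

**Step 5.** Electrophilic sulfur or chlorine may add to the allyl group despite the scavenger, and the chloromethyl ether may hydrolyse on handling. The fallback drops 7 and defers the aryl ether bond.
- From borate 14 (made from 4 and 12 as in step 8), commercial (triisopropylsiloxy)methyl chloride as electrophile would give the 2-boryl 3-(triisopropylsilyloxymethyl) dihydrobenzofuran F6.
- TBAF·3H2O should then cleave both the C–B and O–Si bonds to give the alcohol F5.
- Mitsunobu etherification of F5 with eugenol (1) would return to the route at 16, at the cost of one step.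

## Further compounds

F1 | step 8 | 5-allyl-7-methoxy-2-[3-methoxy-4-(methoxymethoxy)phenyl]benzofuran | C=CCc1cc(OC)c2oc(cc2c1)-c1ccc(OCOC)c(OC)c1
F2 | step 8 | 5-allyl-3-bromo-7-methoxy-2-[3-methoxy-4-(methoxymethoxy)phenyl]benzofuran | C=CCc1cc(OC)c2oc(-c3ccc(OCOC)c(OC)c3)c(Br)c2c1
F3 | step 8 | methyl 5-allyl-7-methoxy-2-[3-methoxy-4-(methoxymethoxy)phenyl]benzofuran-3-carboxylate | C=CCc1cc(OC)c2oc(-c3ccc(OCOC)c(OC)c3)c(C(=O)OC)c2c1
F4 | step 8 | methyl trans-5-allyl-7-methoxy-2-[3-methoxy-4-(methoxymethoxy)phenyl]-2,3-dihydrobenzofuran-3-carboxylate (racemic; the (2S,3S) enantiomer is drawn) | COC(=O)[C@H]1c2cc(CC=C)cc(OC)c2O[C@@H]1c1ccc(OCOC)c(OC)c1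
F5 | step 8 | [(2S,3R)-5-allyl-7-methoxy-2-[3-methoxy-4-(methoxymethoxy)phenyl]-2,3-dihydrobenzofuran-3-yl]methanol | OC[C@H]1c2cc(CC=C)cc(OC)c2O[C@@H]1c1ccc(OCOC)c(OC)c1
F6 | step 5 | (4R,5R)-2-{(2S,3R)-5-allyl-7-methoxy-2-[3-methoxy-4-(methoxymethoxy)phenyl]-3-[(triisopropylsilyloxy)methyl]-2,3-dihydrobenzofuran-2-yl}-4,5-dicyclohexyl-1,3,2-dioxaborolane | CC(C)[Si](OC[C@H]1c2cc(CC=C)cc(OC)c2O[C@]1(B1O[C@H](C2CCCCC2)[C@@H](C2CCCCC2)O1)c1ccc(OCOC)c(OC)c1)(C(C)C)C(C)C
F7 | step 9 | (2R,3R)-5-allyl-3-[(4-allyl-2-methoxyphenoxy)methyl]-7-methoxy-2-[3-methoxy-4-(methoxymethoxy)phenyl]-2,3-dihydrobenzofuran (cis epimer of 16) | C=CCc1ccc(OC[C@H]2c3cc(CC=C)cc(OC)c3O[C@H]2c2ccc(OCOC)c(OC)c2)c(OC)c1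
A1 | alternative 1 | exo ethyl 5-bromo-7-methoxy-cyclopropa[b]benzofuran carboxylate | CCOC(=O)[C@@H]1[C@H]2c3cc(Br)cc(OC)c3O[C@@H]12
A2 | alternative 2 | trans (5-allyl-7-methoxy-2-aryl-2,3-dihydrobenzofuran-3-yl)methanol with the ring B phenol as triisopropylsilyl ether | OC[C@H]1c2cc(CC=C)cc(OC)c2O[C@@H]1c1ccc(O[Si](C(C)C)(C(C)C)C(C)C)c(OC)c1
A3 | alternative 3 | 7-hydroxy analogue of the target with the ring B phenol as methoxymethyl ether | C=CCc1ccc(OC[C@H]2c3cc(CC=C)cc(O)c3O[C@@H]2c2ccc(OCOC)c(OC)c2)c(OC)c1
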